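All runs were generated by integration on assumed constants, and the scatter is random.

I had 3 questions about two flasks.

| setting | larch | alder | Saturday's | Friday's |
|---|---|---|---|---|
| starting material | 0.18 M | 0.60 M | 0.12 M | 0.39 M |
| coupling partner | 0.585 M | 0.585 M | 0.585 M | 0.585 M |
| temperature | 35 °C | 57 °C |  |  |
| remark | run made earlier | run made earlier | at 25 °C throughout | at 25 °C until 2.0 h, from then on at 65 °C |
| time |  |  | 10 h | 10 h |

- larch (time / h: first product / %, starting material / %): 0.200: 4.3, 89.9; 0.667: 11.8, 69.9; 1.33: 19.5, 49.5; 1.50: 20.6, 43.1; 2.50: 26.3, 28.9; 3.00: 27.3, 24.9
- alder (time / min: first product / %, starting material / %): 5.00: 10.9, 73.9; 8.00: 13.2, 63.1; 12.0: 16.0, 49.1; 25.0: 15.8, 28.4; 40.0: 18.5, 15.1; 60.0: 16.9, 9.2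

(readings scatter by 1 percentage point)

- percent here means starting material units held: one side product B counts as two
- what is said of by-product includes crystals
- crystals is a solid; its amount is given per volume of the solution
- steps that have been proposed: coupling partner + other mono adduct -> bis adduct + by-product; starting material + by-product -> side product A; starting material + coupling partner -> other mono adduct + by-product; coupling partner + first product -> bis adduct + by-product; starting material + coupling partner -> first product + by-product; starting material + first product -> side product B; crystals <-> by-product

1. which of the two ends with the higher amount of first product, in percent of the starting material charged ("neither" if they lie within 2 percentage points) (Saturday's / Friday's / neither)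
2. first product at the end, in percent of the starting material charged, Saturday's
3. first product at the end, in percent of the starting material charged, Friday's

I reckoned with two times. The first is the life of the starting material, the time constant of its fall, with [coupling partner] taken as steady (pseudo-first-order). The second is the hours the flask stands at that temperature.

Larch read 69.9 % of starting material at 0.667 h, which gave a life of 1.86 h. Alder read 49.1 % at 12.0 min, which gave 0.281 h. Alder also held more starting material, but I let temperature carry the whole difference, so my lives were rough. Stretched along the temperature, they gave 4.40 h at 25 °C and 0.141 h at 65 °C.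

Friday's hot hours gave 56.6 of what I call lives served, meaning hours at a temperature over the life there. So Friday's reckoned life at its hot temperature was far shorter than its hot period, and I expected its first product to stand hot for hours after its starting material had fallen away. Alder's first product read 18.5 % and then 16.9 % late on, no rise beyond the scatter of 1 percentage point. Saturday's got 2.27 lives, so about 10.3 % of its starting material would remain and still feed first product. I expected Saturday's ahead.

The forecast said Saturday's, with 31 % (26 % to 36 %) for Saturday's and 17 % (7 % to 25 %) for Friday's, reasoning that “the remaining starting material goes quickly, with side reactions competing”.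

The flasks gave Saturday's, with 31.0 % for Saturday's and 9.40 % for Friday's.

    coupling partner + other mono adduct → bis adduct + by-product (k = 0.441 M⁻¹ h⁻¹, Ea = 77.0 kJ mol⁻¹)
    starting material + by-product → side product A (k = 0.224 M⁻¹ h⁻¹, Ea = 73.0 kJ mol⁻¹)
    starting material + coupling partner → other mono adduct + by-product (k = 0.182 M⁻¹ h⁻¹, Ea = 75.0 kJ mol⁻¹)
    coupling partner + first product → bis adduct + by-product (k = 0.0188 M⁻¹ h⁻¹, Ea = 91.0 kJ mol⁻¹)
    starting material + coupling partner → first product + by-product (k = 0.150 M⁻¹ h⁻¹, Ea = 78.0 kJ mol⁻¹)
    starting material + first product → side product B (k = 0.255 M⁻¹ h⁻¹, Ea = 69.0 kJ mol⁻¹)
    crystals ⇌ by-product, rate k7*(cs7 - [by-product]) while solid is left; crystals form when [by-product] > cs7 (solubility = 31.0 mM, k = 1.69 h⁻¹)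
    (constants at 25 °C)

Friday's had 56.6 reckoned hot lives, and in the flask starting material stood at 0.0106 % after 5.00 h, with first product at 16.0 %, and first product then sank to 9.40 % by 10.0 h. The shift in temperature and the step coupling partner + first product → bis adduct + by-product together held Friday's first product down: Friday's ends at 27.5 % with that step struck out, and at 21.8 % without the shift in temperature. Friday's recipe with 0.16 M of starting material serves the same reckoned lives, and it too ended with 0 % of its starting material, while it held 53 % of its own coupling partner and 0.954 % of first product.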